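**Retrosynthetic overview**
- Last bond: the CH2 bridge between C6 of the chromene and C6 of the acetylfilicinic acid ring (ring C) is cut to a 6-formylchromene and acetylfilicinic acid, joined by reductive alkylation.
- Feature used: pyran C4 and the bridge CH2 are each a single carbon on C4a and C6, the two aromatic carbons that flank the C5 oxygen of ring A. Both are traced to the two formyl groups of one mirror-symmetric 3,5-diformyl-2,6-dihydroxy-4-methoxyacetophenone.
- Pyran ring B: C3–C4 by boronic acid Mannich alkenylation of one formyl group, O1–C2 by amine loss and oxa-6π closure. The surviving formyl group is the bridge carbon.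
- The C5 oxygen is carried as a methyl ether, which survives the acidic twofold formylation where an acetal would not. It is freed by BCl3 with the help of the C6 formyl group.
- Ring order: ring A is purchased, ring B is closed in step 2, ring C is made separately (step 4) and attached in step 5.

Key step: step 2

Remark: the target is achiral and its acylfilicinic acid ring is one of several rapidly equilibrating enol tautomers; the route delivers that equilibrium mixture, drawn as the given tautomer.

**Step 1**
Reactants: 1 1-(2,6-dihydroxy-4-methoxyphenyl)ethanone; 2 hexamethylenetetramine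
Product: 3 1-(3,5-diformyl-2,6-dihydroxy-4-methoxyphenyl)ethanone
Conditions: hexamethylenetetramine (5 equiv), CF3CO2H, 90 °C; then 3 M aq. HCl, 90 °C
Reagents that add atoms: hexamethylenetetramine, C1N2CN3CN1CN(C2)C3; water, O
Why: Duff reaction: both free ring carbons lie ortho to one hydroxyl and para to the other, so iminium ions from protonated hexamethylenetetramine aminomethylate them and internal hydride transfer with hydrolysis leaves two formyl groups; the methyl ether and the acetyl group are stable to hot CF3CO2H, whereas a Vilsmeier reagent would attack the ortho-hydroxyacetophenone and is avoided.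

**Step 2**
Reactants: 3 1-(3,5-diformyl-2,6-dihydroxy-4-methoxyphenyl)ethanone; 4 (2-methylprop-1-en-1-yl)boronic acid
Product: 7 8-acetyl-7-hydroxy-5-methoxy-2,2-dimethyl-2H-chromene-6-carbaldehyde, via allylic dibenzylamine 5 (not isolated), via ortho-quinone methide 6 (not isolated)
Conditions: 4 (0.9 equiv, added over several hours), Bn2NH (0.4 equiv), dioxane, 90 °C
Reagents that add atoms: (2-methylprop-1-en-1-yl)boronic acid, CC(C)=CB(O)O
Why: Bn2NH condenses reversibly with one of the two equivalent formyl groups to an iminium ion while 4 binds the neighbouring phenoxide as a tetracoordinate boronate, which passes its 2-methylpropenyl group intramolecularly to the iminium carbon (new C3–C4 bond) to give allylic amine 5; at 90 °C 5 expels Bn2NH, which is thereby turned over, and leaves ortho-quinone methide 6. The 1-oxatriene of 6 closes by thermal oxa-6π electrocyclization onto the ring carbonyl oxygen (new O1–C2 bond, six-membered pyran ring), which also restores the aromatic ring. The closest known reaction is the amine-catalysed condensation of salicylaldehydes with alkenylboronic acids to 2H-chromenes, a Petasis borono-Mannich reaction followed by amine elimination. No stereocentre remains, because the aminated carbon of 5 becomes sp2 and C2 carries two methyl groups. Regioselectivity is needed and is fixed by the substrate: each formyl group has only one free hydroxyl beside it, since the oxygen between the two formyl groups is a methyl ether that can neither bind boron nor form the quinone methide, and the hindered, hydrogen-bonded acetyl group does not form an iminium ion with Bn2NH. Mono-annulation is needed as well and is secured by a slight deficit of 4 added slowly, the second formyl group being expected to react more slowly once the ring has lost one acceptor; unreacted 3 is recovered and recycled.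

**Step 3**
Reactants: 7 8-acetyl-7-hydroxy-5-methoxy-2,2-dimethyl-2H-chromene-6-carbaldehyde
Product: 8 8-acetyl-5,7-dihydroxy-2,2-dimethyl-2H-chromene-6-carbaldehyde
Conditions: BCl3 (3 equiv, 1 M in CH2Cl2), CH2Cl2, −78 → 0 °C; then ice-water
Reagents that add atoms: none
Why: Lewis-acid ether cleavage directed by an ortho carbonyl group: BCl3 held between the C6 formyl oxygen and the C5 methoxy oxygen activates the methyl group for SN2 attack by chloride, and the low temperature should spare the pyran ring and the acetyl group.

**Step 4**
Reactants: 9 2,4,6-trihydroxyacetophenone; 10 iodomethane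
Product: 11 2-acetyl-3,5-dihydroxy-4,4-dimethylcyclohexa-2,5-dien-1-one (acetylfilicinic acid)
Conditions: NaOMe (4 equiv), MeI (2.5 equiv), MeOH, 0 °C → rt; then aq. HCl
Reagents that add atoms: iodomethane, CI
Why: Base-mediated C-alkylation of the phloroglucinol polyanion: the first methyl group makes its ring carbon the most nucleophilic site, so the second enters at the same carbon and dearomatizes the ring to the stable vinylogous acid; under- and over-methylated by-products are removed by crystallization or chromatography.

**Step 5**
Reactants: 8 8-acetyl-5,7-dihydroxy-2,2-dimethyl-2H-chromene-6-carbaldehyde; 11 2-acetyl-3,5-dihydroxy-4,4-dimethylcyclohexa-2,5-dien-1-one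
Product: 13 2-acetyl-6-[(8-acetyl-5,7-dihydroxy-2,2-dimethyl-2H-chromen-6-yl)methyl]-3,5-dihydroxy-4,4-dimethylcyclohexa-2,5-dien-1-one, via Knoevenagel arylidene triketone 12 (not isolated)
Conditions: L-proline (0.2 equiv), Hantzsch ester (diethyl 2,6-dimethyl-1,4-dihydropyridine-3,5-dicarboxylate, 1.2 equiv), CH2Cl2, rt
Reagents that add atoms: none
Why: Three-component reductive alkylation: proline-catalysed Knoevenagel condensation of the aldehyde with the only C–H acidic carbon of 11 gives arylidene triketone 12, whose electron-poor exocyclic alkene accepts hydride from the Hantzsch ester at the former formyl carbon, while the chromene alkene, the aryl ketones and the enols are not reduced; no stereocentre is formed and the product is the target.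

**Compound list**
1 | 1-(2,6-dihydroxy-4-methoxyphenyl)ethanone | CC(=O)c1c(O)cc(OC)cc1O | starting material
2 | hexamethylenetetramine | C1N2CN3CN1CN(C2)C3 | starting material
3 | 1-(3,5-diformyl-2,6-dihydroxy-4-methoxyphenyl)ethanone | CC(=O)c1c(O)c(C=O)c(OC)c(C=O)c1O | intermediate
4 | (2-methylprop-1-en-1-yl)boronic acid | CC(C)=CB(O)O | starting material
5 | 1-{3-[1-(dibenzylamino)-3-methylbut-2-en-1-yl]-5-formyl-2,6-dihydroxy-4-methoxyphenyl}ethanone (racemic) | CC(=O)c1c(O)c(C=O)c(OC)c(C(C=C(C)C)N(Cc2ccccc2)Cc2ccccc2)c1O | intermediate (not isolated)
6 | 2-acetyl-4-formyl-3-hydroxy-5-methoxy-6-(3-methylbut-2-en-1-ylidene)cyclohexa-2,4-dien-1-one, alkenyl group syn to the ring carbonyl | CC(=O)C1=C(O)C(C=O)=C(OC)/C(=C/C=C(C)C)C1=O | intermediate (not isolated)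
7 | 8-acetyl-7-hydroxy-5-methoxy-2,2-dimethyl-2H-chromene-6-carbaldehyde | CC(=O)c1c(O)c(C=O)c(OC)c2C=CC(C)(C)Oc12 | intermediate
8 | 8-acetyl-5,7-dihydroxy-2,2-dimethyl-2H-chromene-6-carbaldehyde | CC(=O)c1c(O)c(C=O)c(O)c2C=CC(C)(C)Oc12 | intermediate
9 | 2,4,6-trihydroxyacetophenone | CC(=O)c1c(O)cc(O)cc1O | starting material
10 | iodomethane | CI | starting material
11 | 2-acetyl-3,5-dihydroxy-4,4-dimethylcyclohexa-2,5-dien-1-one (acetylfilicinic acid) | CC(=O)C1=C(O)C(C)(C)C(O)=CC1=O | intermediate
12 | 2-acetyl-6-[(8-acetyl-5,7-dihydroxy-2,2-dimethyl-2H-chromen-6-yl)methylidene]-3-hydroxy-4,4-dimethylcyclohex-2-ene-1,5-dione (alkene geometry not fixed) | CC(=O)C1=C(O)C(C)(C)C(=O)C(=Cc2c(O)c3C=CC(C)(C)Oc3c(C(C)=O)c2O)C1=O | intermediate (not isolated)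
13 | 2-acetyl-6-[(8-acetyl-5,7-dihydroxy-2,2-dimethyl-2H-chromen-6-yl)methyl]-3,5-dihydroxy-4,4-dimethylcyclohexa-2,5-dien-1-one | CC(=O)C1=C(O)C(C)(C)C(O)=C(Cc2c(O)c3c(c(C(C)=O)c2O)OC(C)(C)C=C3)C1=O | target

**Totals**
Total step count: 5. Longest linear sequence: 4 steps (steps 1, 2, 3 and 5); step 4 is a one-step side branch.

**Steps most likely to fail**

Step 2. The annulation may run on to the second formyl group, or the alkenyl transfer may be slow at an iminium ion that is flanked by two ortho substituents and held in a strong hydrogen bond; protodeboronation of 4 would then compete. The fallback sets out from 1 and builds the pyran before the bridge carbon. Condensation of 1 with 3-methylbut-2-enal (ethylenediammonium diacetate, toluene, reflux) should give, by C-alkylation and oxa-6π closure, 1-(7-hydroxy-5-methoxy-2,2-dimethyl-2H-chromen-8-yl)ethanone F1. A single ortho-formylation of F1 at C6 under non-acidic conditions (MgCl2, Et3N, paraformaldehyde, MeCN, reflux) then comes back to the route at 7.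

Step 3. The Lewis acid may ionize the tertiary allylic C2–O bond of the pyran, or the cleavage may stall because the boron bound to the C7 oxygen ties up the formyl group. The fallback sets out from 9 and replaces the methyl ether by an acetal that is removed with a Brønsted acid.
- Para-selective methoxymethylation of 9 (chloromethyl methyl ether 1.0 equiv, iPr2NEt, CH2Cl2, 0 °C; the ortho hydroxyls are held by the acetyl group) gives 1-[2,6-dihydroxy-4-(methoxymethoxy)phenyl]ethanone F2.
- Twofold magnesium-mediated ortho-formylation (MgCl2, Et3N, paraformaldehyde, MeCN, reflux) gives 1-[3,5-diformyl-2,6-dihydroxy-4-(methoxymethoxy)phenyl]ethanone F3.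
- The annulation of step 2 applied to F3 gives 8-acetyl-7-hydroxy-5-(methoxymethoxy)-2,2-dimethyl-2H-chromene-6-carbaldehyde F4.
- HCl in MeOH at 40 °C, which 2,2-dimethylchromenes tolerate, removes the acetal and comes back to the route at 8.

Step 5. The Knoevenagel condensation may be slow at an aldehyde locked between two hydrogen-bonding hydroxyls; a second molecule of 11 may then add, or hydride may reach the iminium ion before the C–C bond forms. The fallback sets out from 8 and inverts the order of reduction and C–C bond formation. Reductive amination of 8 with morpholine (NaBH(OAc)3, 1,2-dichloroethane, rt) gives the Mannich base 1-[5,7-dihydroxy-2,2-dimethyl-6-(morpholin-4-ylmethyl)-2H-chromen-8-yl]ethanone F5. Heating F5 with 11 (dioxane, 90 °C) alkylates C6 of 11 with loss of morpholine and arrives at 13.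

**Further compounds**
F1 | step 2 | 1-(7-hydroxy-5-methoxy-2,2-dimethyl-2H-chromen-8-yl)ethanone | CC(=O)c1c(O)cc(OC)c2C=CC(C)(C)Oc12
F2 | step 3 | 1-[2,6-dihydroxy-4-(methoxymethoxy)phenyl]ethanone | CC(=O)c1c(O)cc(OCOC)cc1O
F3 | step 3 | 1-[3,5-diformyl-2,6-dihydroxy-4-(methoxymethoxy)phenyl]ethanone | CC(=O)c1c(O)c(C=O)c(OCOC)c(C=O)c1O
F4 | step 3 | 8-acetyl-7-hydroxy-5-(methoxymethoxy)-2,2-dimethyl-2H-chromene-6-carbaldehyde | CC(=O)c1c(O)c(C=O)c(OCOC)c2C=CC(C)(C)Oc12
F5 | step 5 | 1-[5,7-dihydroxy-2,2-dimethyl-6-(morpholin-4-ylmethyl)-2H-chromen-8-yl]ethanone | CC(=O)c1c(O)c(CN2CCOCC2)c(O)c2C=CC(C)(C)Oc12
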